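**Plan**

- Retrosynthetic cuts: last, C8–O and C9–H together (syn-hydration of a C8=C9 alkene); before that, C9–C11 (alkenyl C9 plus primary C11 radical). The ester is carried in the chain fragment from the start.
- Forward order: the decalin is taken intact from (−)-sclareol. Its C11–C16 chain is excised to a C9 ketone, which is turned into the C9 alkenyl iodide 7. The chain acid comes from (S)-citronellol, whose former alkene carbon is the carboxyl carbon lost as CO2. Then coupling, then hydration.
- Enabling feature: in ring B, C9 lies between quaternary C10 and C8. The C9 ketone can therefore enolise or eliminate only toward C8, so the alkenyl iodide and the C8=C9 bond are regiodefined and cannot migrate. The axial methyl on C10 blocks the β face.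
- Stereochemistry: C5 and C10 from sclareol; C13 from (S)-citronellol. C8 and C9 are erased and then re-set together in step 11 by suprafacial H–B addition on the α face with boron at the less hindered C8.

Key step: step 10

Remark: labdane numbering is used for all atoms (C17 = methyl on C8, C20 = methyl on C10). Compound 5 is carried as a C8-epimer mixture (8α-methyl epimer drawn) and 6 with undefined C=N geometry, because both elements vanish in step 6.

**Route**

Step 1
Reactants: 1 (−)-sclareol
Product: 2 8α-acetoxy-13,14,15,16-tetranorlabdan-12-oic acid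
Conditions: RuCl3·xH2O (cat.), NaIO4, CCl4/MeCN/H2O, 40 °C
Reagents that add atoms: sodium periodate (oxygen source), [Na+].[O-]I(=O)(=O)=O
Why: Ru-catalysed periodate oxidation (RuO4 oxidative cleavage) should degrade the vinyl carbinol to the C13 methyl ketone, which closes onto the 8α-hydroxyl as a cyclic enol ether whose C12=C13 bond is then cleaved, leaving C12 as the acid and C13/C16 as the acetate on O8, with no ring stereocentre touched.

Step 2
Reactants: 2 8α-acetoxy-13,14,15,16-tetranorlabdan-12-oic acid
Product: 3 drim-9(11)-en-8α-yl acetate (exocyclic C9=C11 methylene, 8α-OAc)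
Conditions: Pb(OAc)4, Cu(OAc)2 (cat.), pyridine, benzene, 80 °C
Reagents that add atoms: none
Why: Kochi oxidative decarboxylation: the primary C11 radical is oxidised by Cu(II) and loses the only β-hydrogen (C9–H), so the alkene can only be the exocyclic C9=C11 bond.

Step 3
Reactants: 3 drim-9(11)-en-8α-yl acetate
Product: 4 8α-acetoxy-11-nordriman-9-one (C9 ketone; C8 bears OAc α and CH3 β)
Conditions: O3, CH2Cl2/MeOH, −78 °C; Me2S
Reagents that add atoms: ozone, [O-][O+]=O
Why: Ozonolysis (Criegee) of the 1,1-disubstituted alkene removes C11 as formaldehyde and leaves a C9 ketone without α-hydrogen on either side, the tertiary acetate being inert.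

Step 4
Reactants: 4 8α-acetoxy-11-nordriman-9-one
Product: 5 11-nordriman-9-one [(4aS,8aS)-2,5,5,8a-tetramethyloctahydronaphthalen-1(2H)-one, C8 epimers]
Conditions: SmI2, THF/MeOH, −78 °C
Reagents that add atoms: none
Why: SmI2 reductive cleavage of an α-acyloxy ketone (ketyl, loss of acetate, protonation of the samarium enolate) should give the C8–H ketone, whose C8 configuration is irrelevant because it is erased in step 6.

Step 5
Reactants: 5 11-nordriman-9-one
Product: 6 11-nordriman-9-one hydrazone
Conditions: N2H4·H2O, Et3N, EtOH, reflux
Reagents that add atoms: hydrazine, NN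
Why: Hydrazone condensation (first half of the Barton vinyl iodide synthesis) should proceed under forcing conditions on this neopentyl-type ketone, as it does for other ketones next to a quaternary carbon.

Step 6
Reactants: 6 11-nordriman-9-one hydrazone
Product: 7 9-iodo-11-nordrim-8-ene [(4aS,8aS)-1-iodo-2,5,5,8a-tetramethyl-3,4,4a,5,6,7,8,8a-octahydronaphthalene]
Conditions: I2, 1,1,3,3-tetramethylguanidine, THF, 0 °C to rt; then 80 °C
Reagents that add atoms: iodine, II
Why: Barton vinyl iodide synthesis: oxidation to the diazoalkane, iodination with loss of N2 and removal of the only β-hydrogen (C8–H, C10 being quaternary) should give the tetrasubstituted C9 iodide with the double bond fixed at C8=C9, both C8 epimers converging.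

Step 7
Reactants: 8 (S)-citronellol, 9 3-phenylpropanoyl chloride
Product: 10 (S)-citronellyl 3-phenylpropanoate [(3S)-3,7-dimethyloct-6-en-1-yl 3-phenylpropanoate]
Conditions: pyridine, DMAP (cat.), CH2Cl2, 0 °C to rt
Reagents that add atoms: none
Why: Nucleophilic acyl substitution of the acid chloride by the primary alcohol (DMAP catalysis) installs the ester of the target at the outset and leaves the remote stereocentre (future C13) untouched.

Step 8
Reactants: 10 (S)-citronellyl 3-phenylpropanoate
Product: 12 (S)-4-methyl-6-[(3-phenylpropanoyl)oxy]hexanoic acid, via (S)-3-methyl-6-oxohexyl 3-phenylpropanoate 11 (not isolated)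
Conditions: O3, CH2Cl2/MeOH, −78 °C (indicator end-point); Me2S; then NaClO2, NaH2PO4, 2-methyl-2-butene, t-BuOH/H2O, rt
Reagents that add atoms: ozone, [O-][O+]=O; sodium chlorite, [Na+].[O-]Cl=O
Why: Ozonolysis of the electron-rich trisubstituted alkene is much faster than attack on the monosubstituted benzene ring, and Pinnick oxidation of the crude aldehyde should give the acid without touching the ester or the stereocentre, which is γ to the carbonyl and cannot epimerise.

Step 9
Reactants: 12 (S)-4-methyl-6-[(3-phenylpropanoyl)oxy]hexanoic acid
Product: 13 1,3-dioxoisoindolin-2-yl (S)-4-methyl-6-[(3-phenylpropanoyl)oxy]hexanoate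
Conditions: N-hydroxyphthalimide, DIC, DMAP (cat.), CH2Cl2, rt
Reagents that add atoms: N-hydroxyphthalimide, ON1C(=O)c2ccccc2C1=O
Why: Carbodiimide (Steglich-type) esterification should give the redox-active ester that stores the primary C11 radical, its carboxyl carbon being the one sacrificed as CO2.

Step 10
Reactants: 13 1,3-dioxoisoindolin-2-yl (S)-4-methyl-6-[(3-phenylpropanoyl)oxy]hexanoate (2 equiv), 7 9-iodo-11-nordrim-8-ene
Product: 14 (13S)-labd-8-en-15-yl 3-phenylpropanoate
Conditions: NiCl2·6H2O (20 mol %), 2,2′-bipyridine (20 mol %), AgNO3 (0.3 equiv), DMF, undivided cell, Mg anode/RVC cathode, constant current, rt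
Reagents that add atoms: none
Why: Cathodically generated low-valent Ni(bpy) adds oxidatively to the C9–I bond of 7, while single-electron reduction of 13 (at Ni(I) or at the silver-coated cathode) fragments it to phthalimide anion, CO2 and the primary C11 radical; capture of this radical by the alkenyl–Ni(II) species and reductive elimination from Ni(III) form the C9–C11 bond. The closest known reaction type is the Ni-electrocatalytic decarboxylative alkenylation of N-hydroxyphthalimide esters with alkenyl halides (sacrificial Mg anode, Ag additive). No ring is closed and no stereocentre is created: C9 is deliberately kept sp2, so the face on which carbon arrives is of no consequence and the C9–H bond can be made last on the open α face in step 11. The step needs cross- over homo-coupling, retention of the alkene position and tolerance of the ester: the primary radical is unhindered and is released only near the catalyst, the alkenyl–Ni bond flanked by quaternary C10 and the C8 methyl is slow to dimerise, the tetrasubstituted C8=C9 bond is locked in ring B with C10 unable to accept a double bond, and the mild cathodic potential should spare the 3-phenylpropanoate. C13 lies two carbons from the radical centre and keeps its configuration.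

Step 11
Reactants: 14 (13S)-labd-8-en-15-yl 3-phenylpropanoate
Product: 16 (13S)-8α-hydroxylabdan-15-yl 3-phenylpropanoate (target), via (13S)-8α-boryllabdan-15-yl 3-phenylpropanoate 15 (not isolated)
Conditions: BH3·SMe2, THF, 0 °C to rt; then NaBO3·4H2O, THF/H2O, rt
Reagents that add atoms: borane–dimethyl sulfide (boron of 15 only), [BH3-][S+](C)C; sodium perborate (oxygen of 16), [Na+].[Na+].O[B-]1(O)OO[B-](O)(O)OO1
Why: Brown hydroboration–oxidation: BH3 should add suprafacially to the α face of the C8=C9 bond (the β face is shielded by the axial C10 methyl) with boron at C8, the end remote from quaternary C10, so that C9–H (α) and C8–B (α) are set together and perborate oxidation with retention gives the 8α-hydroxyl, a short contact time and near-neutral oxidant sparing the ester.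

**Compound list**

1 | (−)-sclareol [(13R)-labd-14-ene-8α,13-diol] | C=C[C@](C)(O)CC[C@@H]1[C@@]2(C)CCCC(C)(C)[C@@H]2CC[C@@]1(C)O | starting material
2 | 8α-acetoxy-13,14,15,16-tetranorlabdan-12-oic acid | OC(=O)C[C@@H]1[C@@]2(C)CCCC(C)(C)[C@@H]2CC[C@@]1(C)OC(C)=O | intermediate
3 | drim-9(11)-en-8α-yl acetate | C=C1[C@@]2(C)CCCC(C)(C)[C@@H]2CC[C@@]1(C)OC(C)=O | intermediate
4 | 8α-acetoxy-11-nordriman-9-one | O=C1[C@@]2(C)CCCC(C)(C)[C@@H]2CC[C@@]1(C)OC(C)=O | intermediate
5 | 11-nordriman-9-one, 8α-methyl epimer drawn [(2R,4aS,8aS)-2,5,5,8a-tetramethyloctahydronaphthalen-1(2H)-one] | O=C1[C@@]2(C)CCCC(C)(C)[C@@H]2CC[C@H]1C | intermediate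
6 | 11-nordriman-9-one hydrazone (C=N geometry undefined) | NN=C1[C@@]2(C)CCCC(C)(C)[C@@H]2CC[C@H]1C | intermediate
7 | 9-iodo-11-nordrim-8-ene | CC1=C(I)[C@@]2(C)CCCC(C)(C)[C@@H]2CC1 | intermediate
8 | (S)-citronellol | C[C@H](CCO)CCC=C(C)C | starting material
9 | 3-phenylpropanoyl chloride | O=C(Cl)CCc1ccccc1 | starting material
10 | (S)-citronellyl 3-phenylpropanoate | C[C@H](CCOC(=O)CCc1ccccc1)CCC=C(C)C | intermediate
11 | (S)-3-methyl-6-oxohexyl 3-phenylpropanoate | C[C@H](CCOC(=O)CCc1ccccc1)CCC=O | intermediate
12 | (S)-4-methyl-6-[(3-phenylpropanoyl)oxy]hexanoic acid | C[C@H](CCOC(=O)CCc1ccccc1)CCC(=O)O | intermediate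
13 | 1,3-dioxoisoindolin-2-yl (S)-4-methyl-6-[(3-phenylpropanoyl)oxy]hexanoate | C[C@H](CCOC(=O)CCc1ccccc1)CCC(=O)ON1C(=O)c2ccccc2C1=O | intermediate
14 | (13S)-labd-8-en-15-yl 3-phenylpropanoate | CC1=C(CC[C@H](C)CCOC(=O)CCc2ccccc2)[C@@]2(C)CCCC(C)(C)[C@@H]2CC1 | intermediate
15 | (13S)-8α-boryllabdan-15-yl 3-phenylpropanoate (BH2 on C8, α) | C[C@H](CCOC(=O)CCc1ccccc1)CC[C@@H]1[C@@]2(C)CCCC(C)(C)[C@@H]2CC[C@@]1(C)B | intermediate
16 | (13S)-8α-hydroxylabdan-15-yl 3-phenylpropanoate (5S,8R,9R,10S,13S) | C[C@H](CCOC(=O)CCc1ccccc1)CC[C@@H]1[C@@]2(C)CCCC(C)(C)[C@@H]2CC[C@@]1(C)O | target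

**Count and risks**

Total step count: 11. Longest linear sequence: 8 steps (steps 1–6, 10, 11).

Steps most likely to fail:

Step 10. Oxidative addition and radical capture at the doubly flanked, tetrasubstituted alkenyl–nickel centre may be too slow, so that the primary radical dimerises or is reduced and the iodide is hydrodehalogenated. The fallback sets out from acid 12 and iodide 7 and replaces the radical coupling by a polar one. Iododecarboxylation of 12 (PhI(OAc)2, I2, hν, CCl4) should give (R)-5-iodo-3-methylpentyl 3-phenylpropanoate F1. Zinc insertion (Zn dust, LiCl, THF, 40 °C) should give [(R)-3-methyl-5-(3-phenylpropanoyloxy)pentyl]zinc iodide F2, which tolerates the ester. Pd-catalysed Negishi coupling of F2 with 7 (Pd(dppf)Cl2, THF/NMP, 60 °C), a reaction type well established for hindered cycloalkenyl electrophiles, comes back to the route at 14.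

Step 11. Hydroboration of the tetrasubstituted alkene may be sluggish, allowing competing reduction of the ester by borane or migration of boron before oxidation. The fallback sets out from 14 and avoids borane. Epoxidation on the open α face (mCPBA, NaHCO3, CH2Cl2, 0 °C) should give (13S)-8α,9α-epoxylabdan-15-yl 3-phenylpropanoate F3. Titanocene(III)-mediated reductive opening (Cp2TiCl2, Mn, collidine hydrochloride, 1,4-cyclohexadiene, THF) should cleave the more congested C9–O bond homolytically, leaving the titanium alkoxide on C8 with its configuration intact. The tertiary C9 radical then takes hydrogen on the α face, which comes back to the route at 16.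

Step 6. Conversion of the hindered hydrazone may stall, or the iodo-cation stage may divert into a 1,2-methyl shift from C10 or gem-diiodide formation. The fallback sets out from ketone 5 and uses enolate chemistry. Deprotonation at the only enolisable position (KHMDS, THF, −78 °C) and O-triflation with PhNTf2 should give 11-nordrim-8-en-9-yl trifluoromethanesulfonate F4. Nickel-catalysed triflate-to-iodide exchange (Ni(cod)2 cat., NaI, DMA/THF, rt) comes back to the route at 7.

**Further compounds**

F1 | step 10 | (R)-5-iodo-3-methylpentyl 3-phenylpropanoate | C[C@H](CCOC(=O)CCc1ccccc1)CCI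
F2 | step 10 | [(R)-3-methyl-5-(3-phenylpropanoyloxy)pentyl]zinc iodide | C[C@H](CCOC(=O)CCc1ccccc1)CC[Zn]I
F3 | step 11 | (13S)-8α,9α-epoxylabdan-15-yl 3-phenylpropanoate | C[C@H](CCOC(=O)CCc1ccccc1)CC[C@@]12O[C@]1(C)CC[C@H]3C(C)(C)CCC[C@]23C
F4 | step 6 | 11-nordrim-8-en-9-yl trifluoromethanesulfonate | CC1=C(OS(=O)(=O)C(F)(F)F)[C@@]2(C)CCCC(C)(C)[C@@H]2CC1
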